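**Strategy**

Everything rests on cutting the C2–C3 bond of ring C (the pyran ring of the flavan unit). In the forward sense a titanium-mediated carbonyl–olefin metathesis (olefinic ester cyclization) joins C2 and C3 as the enol-ether double bond of a flav-2-ene in one operation. It exploits that O1–C2 with its 2-aryl group is latent in an aryl gallate ester and C4–C3 in an ortho-allyl group, delivered to C4a by Claisen rearrangement. The precursor is a 2-allylaryl 3,4,5-tris(benzyloxy)benzoate carried on the complete, benzyl-protected 1,1,3-triarylpropan-2-ol arm, itself built by two arylative epoxide openings. Hydroboration, oxidation and hydride reduction then set C2 and C3.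

Key step: step 13

Remark: the target is taken exactly as drawn, (1R,2S) in the triarylpropyl arm and (2R,3R) in the flavan; compounds 1, 5, 11 and 17 are taken as commercial.

**Route**

Step 1
Reactants: 1 3,4,5-tris(benzyloxy)benzaldehyde
Product: 2 ethyl (Z)-3-[3,4,5-tris(benzyloxy)phenyl]prop-2-enoate
Conditions: ethyl 2-(diphenoxyphosphoryl)acetate, NaH, THF, −78 → −10 °C
Reagents that add atoms: ethyl 2-(diphenoxyphosphoryl)acetate CCOC(=O)CP(=O)(Oc1ccccc1)Oc1ccccc1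
Why: Horner–Wadsworth–Emmons olefination in the Ando variant, whose diaryl phosphonate collapses kinetically to the (Z)-cinnamate needed for a cis-epoxide.

Step 2
Reactants: 2 ethyl (Z)-3-[3,4,5-tris(benzyloxy)phenyl]prop-2-enoate
Product: 3 ethyl (2R,3R)-3-[3,4,5-tris(benzyloxy)phenyl]oxirane-2-carboxylate (cis)
Conditions: (R,R)-(salen)MnCl [chloro complex of trivalent manganese with (R,R)-N,N'-bis(3,5-di-tert-butylsalicylidene)-1,2-cyclohexanediamine] (cat.), 4-phenylpyridine N-oxide, aq NaOCl (buffered), CH2Cl2, 4 °C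
Reagents that add atoms: sodium hypochlorite [Na+].[O-]Cl
Why: Jacobsen epoxidation, for which cis-cinnamate esters are a well-suited substrate class; the (R,R)-catalyst should deliver oxygen to the face giving the (2R,3R)-cis-glycidate, and any trans-epoxide from stepwise leakage is removed by chromatography.

Step 3
Reactants: 3 ethyl (2R,3R)-3-[3,4,5-tris(benzyloxy)phenyl]oxirane-2-carboxylate
Product: 4 [(2S,3R)-3-[3,4,5-tris(benzyloxy)phenyl]oxiran-2-yl]methanol (cis)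
Conditions: NaBH4, EtOH/THF, 0 °C
Reagents that add atoms: none
Why: Borohydride reduces the α-oxygen-activated glycidic ester to the epoxy alcohol without opening the epoxide, so both stereocentres are carried over.

Step 4
Reactants: 5 3,5-bis(benzyloxy)phenol
Product: 6 3,5-bis(benzyloxy)-4-bromophenol
Conditions: N-bromosuccinimide, CH2Cl2, −78 → −20 °C
Reagents that add atoms: N-bromosuccinimide O=C1CCC(=O)N1Br
Why: Electrophilic bromination of a phenol goes para to the free hydroxyl, here the carbon between the two benzyloxy groups, which fixes the later regiochemistry of ring A; any ortho isomer is separable.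

Step 5
Reactants: 6 3,5-bis(benzyloxy)-4-bromophenol
Product: 7 5-(allyloxy)-1,3-bis(benzyloxy)-2-bromobenzene
Conditions: allyl bromide, K2CO3, acetone, reflux
Reagents that add atoms: allyl bromide C=CCBr
Why: Williamson O-allylation of the phenoxide marks the oxygen that becomes O1 and stores the C3–C4 carbons as the allyl group.

Step 6
Reactants: 7 5-(allyloxy)-1,3-bis(benzyloxy)-2-bromobenzene; 4 [(2S,3R)-3-[3,4,5-tris(benzyloxy)phenyl]oxiran-2-yl]methanol
Product: 9 (2R,3R)-3-[4-(allyloxy)-2,6-bis(benzyloxy)phenyl]-3-[3,4,5-tris(benzyloxy)phenyl]propane-1,2-diol, via arylmagnesium bromide 8 (not isolated)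
Conditions: 7, Mg, THF, 40 °C (3 equiv of 8); then 4, CuI (monovalent copper iodide, 10 mol %), THF, −30 → 0 °C; aq NH4Cl
Reagents that add atoms: none
Why: Copper-catalysed Grignard opening of a 3-aryl-2,3-epoxy alcohol occurs at the benzylic C3 with inversion (SN2), so the cis-epoxide gives the (3R) diarylmethine next to the untouched (2R) carbinol.

Step 7
Reactants: 9 (2R,3R)-3-[4-(allyloxy)-2,6-bis(benzyloxy)phenyl]-3-[3,4,5-tris(benzyloxy)phenyl]propane-1,2-diol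
Product: 10 (2R)-2-[(R)-[4-(allyloxy)-2,6-bis(benzyloxy)phenyl][3,4,5-tris(benzyloxy)phenyl]methyl]oxirane
Conditions: NaH, 1-(p-toluenesulfonyl)imidazole, THF, 0 °C → rt
Reagents that add atoms: none
Why: One-pot selective sulfonylation of the primary alkoxide and intramolecular Williamson displacement by the secondary alkoxide (SN2 at the primary carbon) give the terminal epoxide with the carbinol configuration retained.

Step 8
Reactants: 11 1,3,5-tris(benzyloxy)benzene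
Product: 12 2-bromo-1,3,5-tris(benzyloxy)benzene
Conditions: N-bromosuccinimide, CH2Cl2, −78 °C → 0 °C
Reagents that add atoms: N-bromosuccinimide O=C1CCC(=O)N1Br
Why: Electrophilic bromination of the symmetric, strongly activated arene gives a single monobromide.

Step 9
Reactants: 12 2-bromo-1,3,5-tris(benzyloxy)benzene; 10 (2R)-2-[(R)-[4-(allyloxy)-2,6-bis(benzyloxy)phenyl][3,4,5-tris(benzyloxy)phenyl]methyl]oxirane
Product: 14 (1R,2S)-1-[4-(allyloxy)-2,6-bis(benzyloxy)phenyl]-1-[3,4,5-tris(benzyloxy)phenyl]-3-[2,4,6-tris(benzyloxy)phenyl]propan-2-ol, via arylmagnesium bromide 13 (not isolated)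
Conditions: 12, Mg, THF, 40 °C; then 10, CuI (monovalent copper iodide, 10 mol %), THF, −30 → 0 °C; aq NH4Cl
Reagents that add atoms: none
Why: Copper-catalysed Grignard opening of the terminal epoxide at its primary carbon (SN2) installs the benzylic CH2 of the phloroglucinol ring and leaves both stereocentres untouched.

Step 10
Reactants: 14 (1R,2S)-1-[4-(allyloxy)-2,6-bis(benzyloxy)phenyl]-1-[3,4,5-tris(benzyloxy)phenyl]-3-[2,4,6-tris(benzyloxy)phenyl]propan-2-ol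
Product: 15 tert-butyldimethylsilyl ether of 14, (1R,2S)
Conditions: tert-butyldimethylsilyl triflate, 2,6-lutidine, CH2Cl2, 0 °C → rt
Reagents that add atoms: tert-butyldimethylsilyl trifluoromethanesulfonate CC(C)(C)[Si](C)(C)OS(=O)(=O)C(F)(F)F
Why: Silylation with the silyl triflate protects the hindered secondary alcohol against the later titanium, borane and oxidation steps.

Step 11
Reactants: 15 tert-butyldimethylsilyl ether of 14
Product: 16 2-allyl-3,5-bis(benzyloxy)-4-[(1R,2S)-2-(tert-butyldimethylsilyloxy)-1-[3,4,5-tris(benzyloxy)phenyl]-3-[2,4,6-tris(benzyloxy)phenyl]propyl]phenol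
Conditions: N,N-diethylaniline, 185 °C
Reagents that add atoms: none
Why: Aromatic Claisen rearrangement ([3,3]-sigmatropic) moves the allyl group to the ortho carbon (the future C4a) and frees the phenol that becomes O1; the two ortho positions are equivalent, so one product should form.

Step 12
Reactants: 16 the 2-allylphenol; 17 3,4,5-tris(benzyloxy)benzoic acid
Product: 18 2-allyl-3,5-bis(benzyloxy)-4-[(1R,2S)-2-(tert-butyldimethylsilyloxy)-1-[3,4,5-tris(benzyloxy)phenyl]-3-[2,4,6-tris(benzyloxy)phenyl]propyl]phenyl 3,4,5-tris(benzyloxy)benzoate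
Conditions: DCC, DMAP (cat.), CH2Cl2, rt
Reagents that add atoms: none
Why: Steglich esterification of the phenol brings in ring B and C2 as the ester carbonyl carbon.

Step 13
Reactants: 18 the 2-allylaryl 3,4,5-tris(benzyloxy)benzoate
Product: 20 5,7-bis(benzyloxy)-6-[(1R,2S)-2-(tert-butyldimethylsilyloxy)-1-[3,4,5-tris(benzyloxy)phenyl]-3-[2,4,6-tris(benzyloxy)phenyl]propyl]-2-[3,4,5-tris(benzyloxy)phenyl]-4H-chromene, via titanium alkylidene 19 (not isolated)
Conditions: TiCl4, TMEDA, Zn, PbCl2 (cat.), CH3CHBr2, THF/CH2Cl2, 0 → 65 °C; basic work-up, base-washed silica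
Reagents that add atoms: none
Why: The titanium ethylidene formed in the flask from 1,1-dibromoethane, TiCl4, Zn and TMEDA (Takai–Utimoto reagent) should exchange with the terminal alkene of the allyl group to give the titanium alkylidene 19 at C3 with loss of propene, and this adds across the neighbouring ester C2=O and cycloreverts to the C2=C3 enol ether and a titanium oxo species. The closest known reaction type is the olefinic ester cyclization (carbonyl–olefin metathesis with reduced titanium alkylidenes) used to make cyclic enol ethers. Ring C is closed by this ring-closing metathesis in a six-membered mode with the new double bond endocyclic, between the ortho-disposed O1 and C4a substituents of ring A. No stereocentre is formed, since C2 and C3 become sp2 and are set in steps 14 and 16. The step needs cyclization to win over plain ethylidenation of the ester, which the single ester, the single terminal alkene, their ortho relationship and the alkene-first preference of the ethylidene reagent should secure; benzyl and silyl ethers are inert.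

Step 14
Reactants: 20 the 2-aryl-4H-chromene
Product: 22 (2R,3S)-5,7-bis(benzyloxy)-6-[(1R,2S)-2-(tert-butyldimethylsilyloxy)-1-[3,4,5-tris(benzyloxy)phenyl]-3-[2,4,6-tris(benzyloxy)phenyl]propyl]-2-[3,4,5-tris(benzyloxy)phenyl]chroman-3-ol (2,3-trans), via isopinocampheylborane adduct 21 (not isolated)
Conditions: monoisopinocampheylborane (IpcBH2) prepared from (+)-α-pinene, THF, −25 → 0 °C; then NaOH, H2O2, 0 °C
Reagents that add atoms: hydrogen peroxide OO
Why: Asymmetric hydroboration–oxidation puts boron on C3 (β to the enol-ether oxygen, non-benzylic) and hydrogen on C2 in a syn fashion, giving the 2,3-trans alcohol, and the pinene-derived reagent should select the face that gives (2R,3S) by its usual steric model for 1-arylcycloalkenes.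

Step 15
Reactants: 22 the (2R,3S)-chroman-3-ol
Product: 23 (2R)-5,7-bis(benzyloxy)-6-[(1R,2S)-2-(tert-butyldimethylsilyloxy)-1-[3,4,5-tris(benzyloxy)phenyl]-3-[2,4,6-tris(benzyloxy)phenyl]propyl]-2-[3,4,5-tris(benzyloxy)phenyl]chroman-3-one
Conditions: Dess–Martin periodinane, NaHCO3, CH2Cl2, 0 °C → rt
Reagents that add atoms: none
Why: Dess–Martin oxidation under buffered conditions gives the flavan-3-one and should leave the C2 stereocentre intact.

Step 16
Reactants: 23 the (2R)-chroman-3-one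
Product: 24 (2R,3R)-5,7-bis(benzyloxy)-6-[(1R,2S)-2-(tert-butyldimethylsilyloxy)-1-[3,4,5-tris(benzyloxy)phenyl]-3-[2,4,6-tris(benzyloxy)phenyl]propyl]-2-[3,4,5-tris(benzyloxy)phenyl]chroman-3-ol (2,3-cis)
Conditions: LiB(sec-Bu)3H (L-Selectride), THF, −78 °C
Reagents that add atoms: none
Why: The bulky trialkylborohydride attacks the ketone from the face opposite the C2 aryl group, so the hydroxyl ends up cis to it (2R,3R).

Step 17
Reactants: 24 the (2R,3R)-chroman-3-ol silyl ether; 17 3,4,5-tris(benzyloxy)benzoic acid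
Product: 25 (2R,3R)-5,7-bis(benzyloxy)-6-[(1R,2S)-2-(tert-butyldimethylsilyloxy)-1-[3,4,5-tris(benzyloxy)phenyl]-3-[2,4,6-tris(benzyloxy)phenyl]propyl]-2-[3,4,5-tris(benzyloxy)phenyl]chroman-3-yl 3,4,5-tris(benzyloxy)benzoate
Conditions: DCC, DMAP, CH2Cl2, rt
Reagents that add atoms: none
Why: Steglich esterification acylates the only free hydroxyl (C3–OH, the arm carbinol still being silylated) with retention, since the C3–O bond is not broken.

Step 18
Reactants: 25 the chroman-3-yl gallate silyl ether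
Product: 26 (2R,3R)-5,7-bis(benzyloxy)-6-[(1R,2S)-2-hydroxy-1-[3,4,5-tris(benzyloxy)phenyl]-3-[2,4,6-tris(benzyloxy)phenyl]propyl]-2-[3,4,5-tris(benzyloxy)phenyl]chroman-3-yl 3,4,5-tris(benzyloxy)benzoate
Conditions: HF·pyridine, pyridine, THF, 0 °C → rt
Reagents that add atoms: none
Why: Buffered, non-basic fluoride desilylation frees the arm carbinol while the benzoate ester, the benzyl ethers and the C2 configuration should be left untouched.

Step 19
Reactants: 26 the arm alcohol; 17 3,4,5-tris(benzyloxy)benzoic acid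
Product: 27 heptadecabenzyl ether of the target: (1R,2S)-1-[(2R,3R)-5,7-bis(benzyloxy)-3-[3,4,5-tris(benzyloxy)benzoyloxy]-2-[3,4,5-tris(benzyloxy)phenyl]chroman-6-yl]-1-[3,4,5-tris(benzyloxy)phenyl]-3-[2,4,6-tris(benzyloxy)phenyl]propan-2-yl 3,4,5-tris(benzyloxy)benzoate
Conditions: DCC, DMAP, CH2Cl2, rt → 40 °C
Reagents that add atoms: none
Why: A second Steglich esterification acylates the remaining hindered secondary hydroxyl of the arm with retention, since its C–O bond is not broken.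

Step 20
Reactants: 27 the heptadecabenzyl ether
Product: 28 (1R,2S)-1-[(2R,3R)-5,7-dihydroxy-3-(3,4,5-trihydroxybenzoyloxy)-2-(3,4,5-trihydroxyphenyl)chroman-6-yl]-1-(3,4,5-trihydroxyphenyl)-3-(2,4,6-trihydroxyphenyl)propan-2-yl 3,4,5-trihydroxybenzoate (CNP0240551.2)
Conditions: H2 (1 atm), Pd(OH)2/C, THF/MeOH, rt
Reagents that add atoms: none
Why: Hydrogenolysis removes all seventeen benzyl ethers, while the benzoate esters, the O1–C2 aryl ether and the diarylmethine should survive under neutral conditions.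

**Compound list**

1 | 3,4,5-tris(benzyloxy)benzaldehyde | O=Cc1cc(OCc2ccccc2)c(OCc2ccccc2)c(OCc2ccccc2)c1 | starting material
2 | ethyl (Z)-3-[3,4,5-tris(benzyloxy)phenyl]prop-2-enoate | CCOC(=O)/C=C\c1cc(OCc2ccccc2)c(OCc2ccccc2)c(OCc2ccccc2)c1 | intermediate
3 | ethyl (2R,3R)-3-[3,4,5-tris(benzyloxy)phenyl]oxirane-2-carboxylate | CCOC(=O)[C@@H]1O[C@@H]1c1cc(OCc2ccccc2)c(OCc2ccccc2)c(OCc2ccccc2)c1 | intermediate
4 | [(2S,3R)-3-[3,4,5-tris(benzyloxy)phenyl]oxiran-2-yl]methanol | OC[C@@H]1O[C@@H]1c1cc(OCc2ccccc2)c(OCc2ccccc2)c(OCc2ccccc2)c1 | intermediate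
5 | 3,5-bis(benzyloxy)phenol | Oc1cc(OCc2ccccc2)cc(OCc2ccccc2)c1 | starting material
6 | 3,5-bis(benzyloxy)-4-bromophenol | Oc1cc(OCc2ccccc2)c(Br)c(OCc2ccccc2)c1 | intermediate
7 | 5-(allyloxy)-1,3-bis(benzyloxy)-2-bromobenzene | C=CCOc1cc(OCc2ccccc2)c(Br)c(OCc2ccccc2)c1 | intermediate
8 | [4-(allyloxy)-2,6-bis(benzyloxy)phenyl]magnesium bromide | C=CCOc1cc(OCc2ccccc2)c([Mg]Br)c(OCc2ccccc2)c1 | intermediate
9 | (2R,3R)-3-[4-(allyloxy)-2,6-bis(benzyloxy)phenyl]-3-[3,4,5-tris(benzyloxy)phenyl]propane-1,2-diol | OC[C@H](O)[C@H](c1cc(OCc2ccccc2)c(OCc2ccccc2)c(OCc2ccccc2)c1)c1c(OCc2ccccc2)cc(OCC=C)cc1OCc1ccccc1 | intermediate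
10 | (2R)-2-[(R)-[4-(allyloxy)-2,6-bis(benzyloxy)phenyl][3,4,5-tris(benzyloxy)phenyl]methyl]oxirane | C1O[C@@H]1[C@H](c1cc(OCc2ccccc2)c(OCc2ccccc2)c(OCc2ccccc2)c1)c1c(OCc2ccccc2)cc(OCC=C)cc1OCc1ccccc1 | intermediate
11 | 1,3,5-tris(benzyloxy)benzene | c1c(OCc2ccccc2)cc(OCc2ccccc2)cc1OCc1ccccc1 | starting material
12 | 2-bromo-1,3,5-tris(benzyloxy)benzene | Brc1c(OCc2ccccc2)cc(OCc2ccccc2)cc1OCc1ccccc1 | intermediate
13 | [2,4,6-tris(benzyloxy)phenyl]magnesium bromide | Br[Mg]c1c(OCc2ccccc2)cc(OCc2ccccc2)cc1OCc1ccccc1 | intermediate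
14 | (1R,2S)-1-[4-(allyloxy)-2,6-bis(benzyloxy)phenyl]-1-[3,4,5-tris(benzyloxy)phenyl]-3-[2,4,6-tris(benzyloxy)phenyl]propan-2-ol | O[C@@H](Cc1c(OCc2ccccc2)cc(OCc2ccccc2)cc1OCc1ccccc1)[C@H](c1cc(OCc2ccccc2)c(OCc2ccccc2)c(OCc2ccccc2)c1)c1c(OCc2ccccc2)cc(OCC=C)cc1OCc1ccccc1 | intermediate
15 | tert-butyldimethylsilyl ether of 14 | CC(C)(C)[Si](C)(C)O[C@@H](Cc1c(OCc2ccccc2)cc(OCc2ccccc2)cc1OCc1ccccc1)[C@H](c1cc(OCc2ccccc2)c(OCc2ccccc2)c(OCc2ccccc2)c1)c1c(OCc2ccccc2)cc(OCC=C)cc1OCc1ccccc1 | intermediate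
16 | 2-allyl-3,5-bis(benzyloxy)-4-[(1R,2S)-2-(tert-butyldimethylsilyloxy)-1-[3,4,5-tris(benzyloxy)phenyl]-3-[2,4,6-tris(benzyloxy)phenyl]propyl]phenol | CC(C)(C)[Si](C)(C)O[C@@H](Cc1c(OCc2ccccc2)cc(OCc2ccccc2)cc1OCc1ccccc1)[C@H](c1cc(OCc2ccccc2)c(OCc2ccccc2)c(OCc2ccccc2)c1)c1c(OCc2ccccc2)cc(O)c(CC=C)c1OCc1ccccc1 | intermediate
17 | 3,4,5-tris(benzyloxy)benzoic acid | OC(=O)c1cc(OCc2ccccc2)c(OCc2ccccc2)c(OCc2ccccc2)c1 | starting material
18 | 3,4,5-tris(benzyloxy)benzoate of phenol 16 | CC(C)(C)[Si](C)(C)O[C@@H](Cc1c(OCc2ccccc2)cc(OCc2ccccc2)cc1OCc1ccccc1)[C@H](c1cc(OCc2ccccc2)c(OCc2ccccc2)c(OCc2ccccc2)c1)c1c(OCc2ccccc2)cc(OC(=O)c2cc(OCc3ccccc3)c(OCc3ccccc3)c(OCc3ccccc3)c2)c(CC=C)c1OCc1ccccc1 | intermediate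
19 | dichlorotitanium alkylidene at the former allyl CH of 18 (TMEDA ligand omitted) | CC(C)(C)[Si](C)(C)O[C@@H](Cc1c(OCc2ccccc2)cc(OCc2ccccc2)cc1OCc1ccccc1)[C@H](c1cc(OCc2ccccc2)c(OCc2ccccc2)c(OCc2ccccc2)c1)c1c(OCc2ccccc2)cc(OC(=O)c2cc(OCc3ccccc3)c(OCc3ccccc3)c(OCc3ccccc3)c2)c(CC=[Ti](Cl)Cl)c1OCc1ccccc1 | intermediate
20 | 5,7-bis(benzyloxy)-6-[(1R,2S)-2-(tert-butyldimethylsilyloxy)-1-[3,4,5-tris(benzyloxy)phenyl]-3-[2,4,6-tris(benzyloxy)phenyl]propyl]-2-[3,4,5-tris(benzyloxy)phenyl]-4H-chromene | CC(C)(C)[Si](C)(C)O[C@@H](Cc1c(OCc2ccccc2)cc(OCc2ccccc2)cc1OCc1ccccc1)[C@H](c1cc(OCc2ccccc2)c(OCc2ccccc2)c(OCc2ccccc2)c1)c1c(OCc2ccccc2)cc2c(c1OCc1ccccc1)CC=C(c1cc(OCc3ccccc3)c(OCc3ccccc3)c(OCc3ccccc3)c1)O2 | intermediate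
21 | (2S,3S)-chroman-3-yl(isopinocampheyl)borane from 20 | CC(C)(C)[Si](C)(C)O[C@@H](Cc1c(OCc2ccccc2)cc(OCc2ccccc2)cc1OCc1ccccc1)[C@H](c1cc(OCc2ccccc2)c(OCc2ccccc2)c(OCc2ccccc2)c1)c1c(OCc2ccccc2)cc2c(c1OCc1ccccc1)C[C@H](B[C@@H]1C[C@@H]3C[C@H]([C@H]1C)C3(C)C)[C@@H](c1cc(OCc3ccccc3)c(OCc3ccccc3)c(OCc3ccccc3)c1)O2 | intermediate
22 | (2R,3S)-chroman-3-ol (2,3-trans), silyl-protected arm | CC(C)(C)[Si](C)(C)O[C@@H](Cc1c(OCc2ccccc2)cc(OCc2ccccc2)cc1OCc1ccccc1)[C@H](c1cc(OCc2ccccc2)c(OCc2ccccc2)c(OCc2ccccc2)c1)c1c(OCc2ccccc2)cc2c(c1OCc1ccccc1)C[C@H](O)[C@@H](c1cc(OCc3ccccc3)c(OCc3ccccc3)c(OCc3ccccc3)c1)O2 | intermediate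
23 | (2R)-chroman-3-one, silyl-protected arm | CC(C)(C)[Si](C)(C)O[C@@H](Cc1c(OCc2ccccc2)cc(OCc2ccccc2)cc1OCc1ccccc1)[C@H](c1cc(OCc2ccccc2)c(OCc2ccccc2)c(OCc2ccccc2)c1)c1c(OCc2ccccc2)cc2c(c1OCc1ccccc1)CC(=O)[C@@H](c1cc(OCc3ccccc3)c(OCc3ccccc3)c(OCc3ccccc3)c1)O2 | intermediate
24 | (2R,3R)-chroman-3-ol (2,3-cis), silyl-protected arm | CC(C)(C)[Si](C)(C)O[C@@H](Cc1c(OCc2ccccc2)cc(OCc2ccccc2)cc1OCc1ccccc1)[C@H](c1cc(OCc2ccccc2)c(OCc2ccccc2)c(OCc2ccccc2)c1)c1c(OCc2ccccc2)cc2c(c1OCc1ccccc1)C[C@@H](O)[C@@H](c1cc(OCc3ccccc3)c(OCc3ccccc3)c(OCc3ccccc3)c1)O2 | intermediate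
25 | (2R,3R)-5,7-bis(benzyloxy)-6-[(1R,2S)-2-(tert-butyldimethylsilyloxy)-1-[3,4,5-tris(benzyloxy)phenyl]-3-[2,4,6-tris(benzyloxy)phenyl]propyl]-2-[3,4,5-tris(benzyloxy)phenyl]chroman-3-yl 3,4,5-tris(benzyloxy)benzoate | CC(C)(C)[Si](C)(C)O[C@@H](Cc1c(OCc2ccccc2)cc(OCc2ccccc2)cc1OCc1ccccc1)[C@H](c1cc(OCc2ccccc2)c(OCc2ccccc2)c(OCc2ccccc2)c1)c1c(OCc2ccccc2)cc2c(c1OCc1ccccc1)C[C@@H](OC(=O)c1cc(OCc3ccccc3)c(OCc3ccccc3)c(OCc3ccccc3)c1)[C@@H](c1cc(OCc3ccccc3)c(OCc3ccccc3)c(OCc3ccccc3)c1)O2 | intermediate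
26 | (2R,3R)-5,7-bis(benzyloxy)-6-[(1R,2S)-2-hydroxy-1-[3,4,5-tris(benzyloxy)phenyl]-3-[2,4,6-tris(benzyloxy)phenyl]propyl]-2-[3,4,5-tris(benzyloxy)phenyl]chroman-3-yl 3,4,5-tris(benzyloxy)benzoate | O[C@@H](Cc1c(OCc2ccccc2)cc(OCc2ccccc2)cc1OCc1ccccc1)[C@H](c1cc(OCc2ccccc2)c(OCc2ccccc2)c(OCc2ccccc2)c1)c1c(OCc2ccccc2)cc2c(c1OCc1ccccc1)C[C@@H](OC(=O)c1cc(OCc3ccccc3)c(OCc3ccccc3)c(OCc3ccccc3)c1)[C@@H](c1cc(OCc3ccccc3)c(OCc3ccccc3)c(OCc3ccccc3)c1)O2 | intermediate
27 | heptadecabenzyl ether of the target (arm 3,4,5-tris(benzyloxy)benzoate of 26) | O=C(O[C@@H](Cc1c(OCc2ccccc2)cc(OCc2ccccc2)cc1OCc1ccccc1)[C@H](c1cc(OCc2ccccc2)c(OCc2ccccc2)c(OCc2ccccc2)c1)c1c(OCc2ccccc2)cc2c(c1OCc1ccccc1)C[C@@H](OC(=O)c1cc(OCc3ccccc3)c(OCc3ccccc3)c(OCc3ccccc3)c1)[C@@H](c1cc(OCc3ccccc3)c(OCc3ccccc3)c(OCc3ccccc3)c1)O2)c1cc(OCc2ccccc2)c(OCc2ccccc2)c(OCc2ccccc2)c1 | intermediate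
28 | (1R,2S)-1-[(2R,3R)-5,7-dihydroxy-3-(3,4,5-trihydroxybenzoyloxy)-2-(3,4,5-trihydroxyphenyl)chroman-6-yl]-1-(3,4,5-trihydroxyphenyl)-3-(2,4,6-trihydroxyphenyl)propan-2-yl 3,4,5-trihydroxybenzoate | O=C(O[C@@H](Cc1c(O)cc(O)cc1O)[C@H](c1cc(O)c(O)c(O)c1)c1c(O)cc2c(c1O)C[C@@H](OC(=O)c1cc(O)c(O)c(O)c1)[C@@H](c1cc(O)c(O)c(O)c1)O2)c1cc(O)c(O)c(O)c1 | target

**Summary**

Total step count: 20
Longest linear sequence: 17 steps (steps 1–3, 6, 7, 9–20)

Steps most likely to fail: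

1. Step 6. The di-ortho-substituted aryl Grignard may attack the hindered benzylic C3 too slowly, so that attack at C2, epoxide rearrangement or copper-mediated loss of the allyl ether take over. The fallback sets out from 5 and 4 and comes back at 9. Silylation of 5 (iPr3SiCl, imidazole, DMF) gives [3,5-bis(benzyloxy)phenoxy]tri(propan-2-yl)silane F1. BF3·OEt2 (CH2Cl2, −78 °C) should then open 4 at the benzylic carbon by Friedel–Crafts attack of F1 with inversion, the bulky silyloxy group steering the electrophile to the ring carbon between the two benzyloxy groups, to give (2R,3R)-3-[2,6-bis(benzyloxy)-4-(triisopropylsilyloxy)phenyl]-3-[3,4,5-tris(benzyloxy)phenyl]propane-1,2-diol F2. CsF and allyl bromide in DMF exchange the aryl silyl ether for the allyl ether, the aliphatic hydroxyls staying free, which gives 9.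

2. Step 13. The titanium ethylidene may simply ethylidenate the ester carbonyl to an acyclic enol ether instead of starting at the alkene, and the acid-labile 2-aryl-4H-chromene may hydrolyse on work-up. The fallback sets out from 18 and comes back at 20. Petasis methylenation (Cp2TiMe2, toluene, 70 °C) converts the aryl ester into the 1-[3,4,5-tris(benzyloxy)phenyl]vinyl ether of phenol 16 F3. Ring-closing metathesis of its two terminal alkenes with the second-generation Grubbs catalyst (H2IMes)(PCy3)Cl2Ru=CHPh (toluene, 70 °C) then gives 20.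

3. Step 14. The remote stereocentres give no bias, so everything depends on the reagent; poor facial selectivity, slow addition of the bulky borane, or β-elimination of the β-aryloxy borane with opening of ring C may result. The fallback sets out from 20 and comes back at 24. Hydroboration with BH3·SMe2 and NaOH/H2O2 gives the 2,3-trans chroman-3-ol diastereomer mixture F4 (both ring-C configurations). Dess–Martin oxidation gives the chroman-3-one C2-epimer mixture F5, whose C2 (benzylic, α to oxygen and carbonyl) epimerizes under base. Noyori-type asymmetric transfer hydrogenation with dynamic kinetic resolution (RuCl(p-cymene)(TsDPEN), the ligand antipode chosen for the 3R carbinol, HCO2H/Et3N) should funnel both epimers into the 2,3-cis (2R,3R) alcohol 24.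

Further compounds
F1 | step 6 | [3,5-bis(benzyloxy)phenoxy]tri(propan-2-yl)silane | CC(C)[Si](Oc1cc(OCc2ccccc2)cc(OCc2ccccc2)c1)(C(C)C)C(C)C
F2 | step 6 | (2R,3R)-3-[2,6-bis(benzyloxy)-4-(triisopropylsilyloxy)phenyl]-3-[3,4,5-tris(benzyloxy)phenyl]propane-1,2-diol | OC[C@H](O)[C@H](c1cc(OCc2ccccc2)c(OCc2ccccc2)c(OCc2ccccc2)c1)c1c(OCc2ccccc2)cc(O[Si](C(C)C)(C(C)C)C(C)C)cc1OCc1ccccc1
F3 | step 13 | 1-[3,4,5-tris(benzyloxy)phenyl]vinyl ether of phenol 16 | CC(C)(C)[Si](C)(C)O[C@@H](Cc1c(OCc2ccccc2)cc(OCc2ccccc2)cc1OCc1ccccc1)[C@H](c1cc(OCc2ccccc2)c(OCc2ccccc2)c(OCc2ccccc2)c1)c1c(OCc2ccccc2)cc(OC(=C)c2cc(OCc3ccccc3)c(OCc3ccccc3)c(OCc3ccccc3)c2)c(CC=C)c1OCc1ccccc1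
F4 | step 14 | 2,3-trans chroman-3-ols corresponding to 22, both ring-C configurations (C2 and C3 left unspecified) | CC(C)(C)[Si](C)(C)O[C@@H](Cc1c(OCc2ccccc2)cc(OCc2ccccc2)cc1OCc1ccccc1)[C@H](c1cc(OCc2ccccc2)c(OCc2ccccc2)c(OCc2ccccc2)c1)c1c(OCc2ccccc2)cc2c(c1OCc1ccccc1)CC(O)C(c1cc(OCc3ccccc3)c(OCc3ccccc3)c(OCc3ccccc3)c1)O2
F5 | step 14 | chroman-3-one corresponding to 23 as the C2-epimer mixture (C2 left unspecified) | CC(C)(C)[Si](C)(C)O[C@@H](Cc1c(OCc2ccccc2)cc(OCc2ccccc2)cc1OCc1ccccc1)[C@H](c1cc(OCc2ccccc2)c(OCc2ccccc2)c(OCc2ccccc2)c1)c1c(OCc2ccccc2)cc2c(c1OCc1ccccc1)CC(=O)C(c1cc(OCc3ccccc3)c(OCc3ccccc3)c(OCc3ccccc3)c1)O2
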